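**Strategy**

The route rests on cutting both C–C bonds of furan C2, the oxygen-bearing CH of the dihydrobenzofuran that lies between the diarylmethine carbon and the benzylic C3H2 attached to the benzofuran benzo ring. Because this carbon carries one heteroatom and two carbon neighbours, a Matteson homologation can build it in one operation: LiCHCl2 inserts a CHCl unit into the C–B bond of diarylmethylboronate 12, and benzyl Grignard 18 displaces chloride, leaving a C–B bond that later becomes the ring C–O bond. Precursor 12 is the (S,S)-1,2-dicyclohexylethane-1,2-diol ester of the (R)-boronic acid whose carbon bears the 3,4-dibenzyloxyphenyl group and C8 of penta-O-benzylcatechin.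

Key step: step 12

Remark (auxiliary): with LiCHCl2/ZnCl2, (R,R)-1,2-diol boronates give (αS)-chlorides and (S,S)-diol boronates give (αR)-chlorides; the (αR) series is needed in steps 6 and 12, so the (S,S)-diol 6 is used throughout, since the (R,R)-diol would lead to the 2R-dihydrofuran after the invertive ring closure.

Remark (names): DICHED = 1,2-dicyclohexylethane-1,2-diol; "penta-O-benzylcatechin-8-yl" = (2R,3S)-3,5,7-tris(benzyloxy)-2-[3,4-bis(benzyloxy)phenyl]chroman-8-yl; catechin rings are A (benzo), B (catechol) and C (pyran).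

Remark (supply): 5, 6 and 8 are taken as commercial reagents.

**Route**

Step 1
Reactants: 1 (+)-catechin
Product: 2 5,7,3',4'-tetra-O-benzyl-(+)-catechin
Conditions: BnBr, K2CO3, DMF, 0 °C → rt
Reagents that add atoms: benzyl bromide, BrCc1ccccc1
Why: Williamson etherification in which K2CO3 deprotonates only the four phenols and not the secondary C3–OH, so benzyl bromide should cap them selectively without touching the C2/C3 stereocentres.

Step 2
Reactants: 2 5,7,3',4'-tetra-O-benzyl-(+)-catechin
Product: 3 8-bromo-5,7,3',4'-tetra-O-benzylcatechin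
Conditions: NBS (1 equiv), THF, −40 → 0 °C
Reagents that add atoms: N-bromosuccinimide, BrN1C(=O)CCC1=O
Why: Electrophilic aromatic bromination, in which C8 of ring A (flanked by the 7-benzyloxy group and the pyran oxygen) is the most nucleophilic position of 5,7-di-O-alkyl flavan-3-ols and should be brominated in preference to C6.

Step 3
Reactants: 3 8-bromo-5,7,3',4'-tetra-O-benzylcatechin
Product: 4 8-bromo-3,5,7,3',4'-penta-O-benzylcatechin
Conditions: NaH, BnBr, DMF, 0 °C → rt
Reagents that add atoms: benzyl bromide, BrCc1ccccc1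
Why: Williamson etherification of the secondary alkoxide gives a 3-O-benzyl ether that tolerates organolithium and Grignard reagents and falls off in the final hydrogenolysis.

Step 4
Reactants: 5 diisopropyl (dichloromethyl)boronate, 6 (1S,2S)-1,2-dicyclohexylethane-1,2-diol
Product: 7 (4S,5S)-4,5-dicyclohexyl-2-(dichloromethyl)-1,3,2-dioxaborolane
Conditions: toluene, rt; evaporation of propan-2-ol under vacuum
Reagents that add atoms: none
Why: Boronic ester transesterification, in which the chelating 1,2-diol displaces both isopropoxy groups and removal of volatile propan-2-ol drives the exchange to the C2-symmetric dioxaborolane.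

Step 5
Reactants: 8 1,2-bis(benzyloxy)-4-bromobenzene
Product: 9 [3,4-bis(benzyloxy)phenyl]magnesium bromide (THF solution, titrated)
Conditions: Mg turnings (I2-activated), THF, 40 °C
Reagents that add atoms: magnesium, [Mg]
Why: Grignard formation by magnesium insertion into an aryl bromide, to which the benzyl ethers are inert.

Step 6
Reactants: 4 8-bromo-3,5,7,3',4'-penta-O-benzylcatechin, 7 (4S,5S)-4,5-dicyclohexyl-2-(dichloromethyl)-1,3,2-dioxaborolane, 9 [3,4-bis(benzyloxy)phenyl]magnesium bromide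
Product: 12 (S,S)-DICHED ester of (R)-[3,4-bis(benzyloxy)phenyl](penta-O-benzylcatechin-8-yl)methylboronic acid, via 8-lithio-penta-O-benzylcatechin 10 (not isolated), via (R)-chloro(catechin-8-yl)methylboronic ester 11 (not isolated)
Conditions: n-BuLi, THF, −78 °C; 7, −78 °C; ZnCl2, −78 °C → rt; then 9 (excess), −78 °C → rt
Reagents that add atoms: none
Why: Bromine–lithium exchange gives the C8 aryllithium, which adds to boron of 7 so that the aryl group undergoes a ZnCl2-assisted 1,2-shift (Matteson homologation) with loss of the chloride selected by the (S,S)-diol to give (R)-chloride 11, whereupon Grignard 9 adds to boron and its aryl group migrates with inversion at carbon, which should fix the R methine of 12.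

Step 7
Reactants: 13 2,4,6-trihydroxybenzaldehyde
Product: 14 2,4-bis(benzyloxy)-6-hydroxybenzaldehyde
Conditions: BnBr (2.1 equiv), K2CO3, DMF, 0 °C → rt
Reagents that add atoms: benzyl bromide, BrCc1ccccc1
Why: Williamson etherification in which the 4-OH and one ortho-OH are benzylated while the remaining ortho-OH, hydrogen-bonded to the aldehyde and least reactive, should stay free with about two equivalents of halide.

Step 8
Reactants: 14 2,4-bis(benzyloxy)-6-hydroxybenzaldehyde
Product: 15 2,4-bis(benzyloxy)-6-(methoxymethoxy)benzaldehyde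
Conditions: NaH, MOMCl, DMF, 0 °C → rt
Reagents that add atoms: chloromethyl methyl ether, COCCl
Why: O-alkylation of the chelated phenoxide gives a methoxymethyl acetal that tolerates organomagnesium chemistry and can later be removed without touching benzyl ethers.

Step 9
Reactants: 15 2,4-bis(benzyloxy)-6-(methoxymethoxy)benzaldehyde
Product: 16 [2,4-bis(benzyloxy)-6-(methoxymethoxy)phenyl]methanol
Conditions: NaBH4, THF/MeOH, 0 °C
Reagents that add atoms: none
Why: Hydride reduction of the aryl aldehyde to the benzylic alcohol, with all ethers inert.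

Step 10
Reactants: 16 [2,4-bis(benzyloxy)-6-(methoxymethoxy)phenyl]methanol
Product: 17 1,5-bis(benzyloxy)-2-(chloromethyl)-3-(methoxymethoxy)benzene (used crude at once)
Conditions: MsCl, Et3N, MeCN/THF, −10 → 0 °C; cold aqueous NaHCO3 work-up
Reagents that add atoms: methanesulfonyl chloride, CS(=O)(=O)Cl
Why: O-sulfonylation followed by rapid displacement of the electron-rich benzylic sulfonate by the chloride released from the reagent should give the benzylic chloride under non-acidic conditions that spare the methoxymethyl ether.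

Step 11
Reactants: 17 1,5-bis(benzyloxy)-2-(chloromethyl)-3-(methoxymethoxy)benzene
Product: 18 [2,4-bis(benzyloxy)-6-(methoxymethoxy)benzyl]magnesium chloride (THF solution, titrated)
Conditions: Mg turnings (I2-activated), THF, 0 °C, slow addition, high dilution
Reagents that add atoms: magnesium, [Mg]
Why: Grignard formation by magnesium insertion into the benzylic C–Cl bond, run cold and dilute to suppress Wurtz-type homocoupling.

Step 12
Reactants: 12 (S,S)-DICHED ester of (R)-[3,4-bis(benzyloxy)phenyl](penta-O-benzylcatechin-8-yl)methylboronic acid, 19 dichloromethane, 18 [2,4-bis(benzyloxy)-6-(methoxymethoxy)benzyl]magnesium chloride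
Product: 21 (S,S)-DICHED ester of (1R,2R)-1-[3,4-bis(benzyloxy)phenyl]-3-[2,4-bis(benzyloxy)-6-(methoxymethoxy)phenyl]-1-(penta-O-benzylcatechin-8-yl)propan-2-ylboronic acid, via (1R,2R)-1-chloro-2,2-diarylethylboronic ester 20 (not isolated)
Conditions: n-BuLi, 19, THF, −100 °C; 12; ZnCl2, −100 °C → rt; then 18 (excess), −78 °C → rt
Reagents that add atoms: none
Why: LiCHCl2 adds to the boron of 12 and, on warming with ZnCl2, the diarylmethyl group shifts from boron to carbon with retention at the methine while one chloride leaves, giving (R)-chloride 20; Grignard 18 then adds to boron and its benzyl group shifts with inversion at the chlorinated carbon, so that the methine–C2 and C2–C3 bonds of the future dihydrofuran are both in place in 21. The closest known reaction type is the Matteson homologation of secondary alkylboronic esters of C2-symmetric diols followed by Grignard displacement, applied here to a bulkier, doubly benzylic migrating group. No ring is closed. The new stereocentre (future furan C2, R in 21) is set by the (S,S)-diol, which under ZnCl2 chelation selects which chloride of the dichloromethyl borate leaves, independently of the neighbouring methine and the catechin unit. The step needs attack of LiCHCl2 at boron in preference to deprotonation of the acidic diarylmethine C–H, and stereospecific migrations (retentive, then invertive); fast borate formation at −100 °C, the high migratory aptitude of a secondary benzylic group and chloride scavenging by ZnCl2 should secure these.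

Step 13
Reactants: 21 (S,S)-DICHED ester of the (1R,2R)-propan-2-ylboronic acid
Product: 22 (1R,2R)-1-[3,4-bis(benzyloxy)phenyl]-3-[2,4-bis(benzyloxy)-6-(methoxymethoxy)phenyl]-1-(penta-O-benzylcatechin-8-yl)propan-2-ol
Conditions: H2O2 (30 %), NaOH (aq), THF, 0 °C → rt
Reagents that add atoms: hydrogen peroxide, OO
Why: Alkaline peroxide oxidation of the C–B bond proceeds by 1,2-shift of carbon from boron to oxygen with retention, so the (2R)-carbinol should form and the diol auxiliary is released for recovery.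

Step 14
Reactants: 22 (1R,2R)-propan-2-ol with the methoxymethyl ether
Product: 23 (1R,2R)-1-[3,4-bis(benzyloxy)phenyl]-3-[2,4-bis(benzyloxy)-6-hydroxyphenyl]-1-(penta-O-benzylcatechin-8-yl)propan-2-ol
Conditions: HCl (cat.), MeOH/THF, 45 °C
Reagents that add atoms: none
Why: Acid-catalysed acetal exchange with methanol removes the methoxymethyl group as dimethoxymethane while the benzyl ethers, the non-benzylic secondary alcohol and the flavan stereocentres should be unaffected.

Step 15
Reactants: 23 (1R,2R)-phenol alcohol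
Product: 24 (2R,3S)-8-{(R)-[(2S)-4,6-bis(benzyloxy)-2,3-dihydro-1-benzofuran-2-yl][3,4-bis(benzyloxy)phenyl]methyl}-3,5,7-tris(benzyloxy)-2-[3,4-bis(benzyloxy)phenyl]chroman
Conditions: PPh3, DIAD, THF, 0 °C → rt
Reagents that add atoms: none
Why: Intramolecular Mitsunobu etherification in which the phenol, the only acidic O–H, displaces the oxyphosphonium-activated carbinol in a 5-exo-tet SN2 closure, inverting C2 from R to S and forming the dihydrofuran ring.

Step 16
Reactants: 24 nona-O-benzyl ether of the target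
Product: 25 (2R,3S)-8-{(R)-[(2S)-4,6-dihydroxy-2,3-dihydro-1-benzofuran-2-yl](3,4-dihydroxyphenyl)methyl}-2-(3,4-dihydroxyphenyl)chroman-3,5,7-triol (CNP0280971.2)
Conditions: H2 (1 atm), Pd(OH)2/C, THF/MeOH, rt
Reagents that add atoms: none
Why: Catalytic hydrogenolysis cleaves the nine O-benzyl ethers under neutral conditions, under which the homobenzylic C2–O bond of the dihydrofuran and the flavan C–O bonds should persist as in deprotections of benzylated flavan-3-ols.

**Compound list**

1 | (+)-catechin | O[C@H]1Cc2c(O)cc(O)cc2O[C@@H]1c1ccc(O)c(O)c1 | starting material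
2 | 5,7,3',4'-tetra-O-benzyl-(+)-catechin | O[C@H]1Cc2c(OCc9ccccc9)cc(OCc9ccccc9)cc2O[C@@H]1c1ccc(OCc9ccccc9)c(OCc9ccccc9)c1 | intermediate
3 | 8-bromo-5,7,3',4'-tetra-O-benzylcatechin | Brc1c(OCc9ccccc9)cc(OCc9ccccc9)c2c1O[C@H](c1ccc(OCc9ccccc9)c(OCc9ccccc9)c1)[C@@H](O)C2 | intermediate
4 | 8-bromo-3,5,7,3',4'-penta-O-benzylcatechin | Brc1c(OCc9ccccc9)cc(OCc9ccccc9)c2c1O[C@H](c1ccc(OCc9ccccc9)c(OCc9ccccc9)c1)[C@@H](OCc9ccccc9)C2 | intermediate
5 | diisopropyl (dichloromethyl)boronate | ClC(Cl)B(OC(C)C)OC(C)C | starting material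
6 | (1S,2S)-1,2-dicyclohexylethane-1,2-diol, (S,S)-DICHED | O[C@@H](C1CCCCC1)[C@H](C1CCCCC1)O | starting material
7 | (4S,5S)-4,5-dicyclohexyl-2-(dichloromethyl)-1,3,2-dioxaborolane | ClC(Cl)B1O[C@@H](C2CCCCC2)[C@H](C2CCCCC2)O1 | intermediate
8 | 1,2-bis(benzyloxy)-4-bromobenzene | Brc1ccc(OCc9ccccc9)c(OCc9ccccc9)c1 | starting material
9 | [3,4-bis(benzyloxy)phenyl]magnesium bromide | Br[Mg]c1ccc(OCc9ccccc9)c(OCc9ccccc9)c1 | intermediate
10 | 8-lithio-3,5,7,3',4'-penta-O-benzylcatechin | [Li]c1c(OCc9ccccc9)cc(OCc9ccccc9)c2c1O[C@H](c1ccc(OCc9ccccc9)c(OCc9ccccc9)c1)[C@@H](OCc9ccccc9)C2 | intermediate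
11 | (S,S)-DICHED ester of (R)-chloro(penta-O-benzylcatechin-8-yl)methylboronic acid | Cl[C@H](B1O[C@@H](C2CCCCC2)[C@H](C2CCCCC2)O1)c1c(OCc9ccccc9)cc(OCc9ccccc9)c3c1O[C@H](c1ccc(OCc9ccccc9)c(OCc9ccccc9)c1)[C@@H](OCc9ccccc9)C3 | intermediate
12 | (S,S)-DICHED ester of (R)-[3,4-bis(benzyloxy)phenyl](penta-O-benzylcatechin-8-yl)methylboronic acid | B1(O[C@@H](C2CCCCC2)[C@H](C2CCCCC2)O1)[C@H](c1ccc(OCc9ccccc9)c(OCc9ccccc9)c1)c1c(OCc9ccccc9)cc(OCc9ccccc9)c3c1O[C@H](c1ccc(OCc9ccccc9)c(OCc9ccccc9)c1)[C@@H](OCc9ccccc9)C3 | intermediate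
13 | 2,4,6-trihydroxybenzaldehyde | O=Cc1c(O)cc(O)cc1O | starting material
14 | 2,4-bis(benzyloxy)-6-hydroxybenzaldehyde | Oc1cc(OCc9ccccc9)cc(OCc9ccccc9)c1C=O | intermediate
15 | 2,4-bis(benzyloxy)-6-(methoxymethoxy)benzaldehyde | COCOc1cc(OCc9ccccc9)cc(OCc9ccccc9)c1C=O | intermediate
16 | [2,4-bis(benzyloxy)-6-(methoxymethoxy)phenyl]methanol | COCOc1cc(OCc9ccccc9)cc(OCc9ccccc9)c1CO | intermediate
17 | 1,5-bis(benzyloxy)-2-(chloromethyl)-3-(methoxymethoxy)benzene | COCOc1cc(OCc9ccccc9)cc(OCc9ccccc9)c1CCl | intermediate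
18 | [2,4-bis(benzyloxy)-6-(methoxymethoxy)benzyl]magnesium chloride | COCOc1cc(OCc9ccccc9)cc(OCc9ccccc9)c1C[Mg]Cl | intermediate
19 | dichloromethane | ClCCl | starting material
20 | (S,S)-DICHED ester of (1R,2R)-1-chloro-2-[3,4-bis(benzyloxy)phenyl]-2-(penta-O-benzylcatechin-8-yl)ethylboronic acid | Cl[C@H](B1O[C@@H](C2CCCCC2)[C@H](C2CCCCC2)O1)[C@H](c1ccc(OCc9ccccc9)c(OCc9ccccc9)c1)c1c(OCc9ccccc9)cc(OCc9ccccc9)c3c1O[C@H](c1ccc(OCc9ccccc9)c(OCc9ccccc9)c1)[C@@H](OCc9ccccc9)C3 | intermediate
21 | (S,S)-DICHED ester of (1R,2R)-1-[3,4-bis(benzyloxy)phenyl]-3-[2,4-bis(benzyloxy)-6-(methoxymethoxy)phenyl]-1-(penta-O-benzylcatechin-8-yl)propan-2-ylboronic acid | COCOc1cc(OCc9ccccc9)cc(OCc9ccccc9)c1C[C@@H](B1O[C@@H](C2CCCCC2)[C@H](C2CCCCC2)O1)[C@H](c1ccc(OCc9ccccc9)c(OCc9ccccc9)c1)c1c(OCc9ccccc9)cc(OCc9ccccc9)c3c1O[C@H](c1ccc(OCc9ccccc9)c(OCc9ccccc9)c1)[C@@H](OCc9ccccc9)C3 | intermediate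
22 | (1R,2R)-1-[3,4-bis(benzyloxy)phenyl]-3-[2,4-bis(benzyloxy)-6-(methoxymethoxy)phenyl]-1-(penta-O-benzylcatechin-8-yl)propan-2-ol | COCOc1cc(OCc9ccccc9)cc(OCc9ccccc9)c1C[C@@H](O)[C@H](c1ccc(OCc9ccccc9)c(OCc9ccccc9)c1)c1c(OCc9ccccc9)cc(OCc9ccccc9)c3c1O[C@H](c1ccc(OCc9ccccc9)c(OCc9ccccc9)c1)[C@@H](OCc9ccccc9)C3 | intermediate
23 | (1R,2R)-1-[3,4-bis(benzyloxy)phenyl]-3-[2,4-bis(benzyloxy)-6-hydroxyphenyl]-1-(penta-O-benzylcatechin-8-yl)propan-2-ol | Oc1cc(OCc9ccccc9)cc(OCc9ccccc9)c1C[C@@H](O)[C@H](c1ccc(OCc9ccccc9)c(OCc9ccccc9)c1)c1c(OCc9ccccc9)cc(OCc9ccccc9)c3c1O[C@H](c1ccc(OCc9ccccc9)c(OCc9ccccc9)c1)[C@@H](OCc9ccccc9)C3 | intermediate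
24 | nona-O-benzyl ether of the target: (2R,3S)-8-{(R)-[(2S)-4,6-bis(benzyloxy)-2,3-dihydro-1-benzofuran-2-yl][3,4-bis(benzyloxy)phenyl]methyl}-3,5,7-tris(benzyloxy)-2-[3,4-bis(benzyloxy)phenyl]chroman | c9ccccc9COc1cc(OCc9ccccc9)c2c(c1)O[C@H]([C@H](c1ccc(OCc9ccccc9)c(OCc9ccccc9)c1)c1c(OCc9ccccc9)cc(OCc9ccccc9)c3c1O[C@H](c1ccc(OCc9ccccc9)c(OCc9ccccc9)c1)[C@@H](OCc9ccccc9)C3)C2 | intermediate
25 | CNP0280971.2, (2R,3S)-8-{(R)-[(2S)-4,6-dihydroxy-2,3-dihydro-1-benzofuran-2-yl](3,4-dihydroxyphenyl)methyl}-2-(3,4-dihydroxyphenyl)chroman-3,5,7-triol | Oc1cc(O)c2c(c1)O[C@H]([C@H](c1ccc(O)c(O)c1)c1c(O)cc(O)c3c1O[C@H](c1ccc(O)c(O)c1)[C@@H](O)C3)C2 | target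

**Step count and risks**

Total step count: 16. Longest linear sequence: 10 steps (7, 8, 9, 10, 11, 12, 13, 14, 15, 16); the catechin branch needs 9 (1, 2, 3, 6, 12–16).

Steps most likely to fail:

1. Step 12. LiCHCl2 may deprotonate the acidic, doubly benzylic C–H of 12 instead of attacking the shielded boron, costing material or methine configuration. Migration of the bulky group may be slow enough for oxygen-to-carbon migration to compete. In the second stage, hindered 20 may be captured slowly by 18, so that chloride exchange epimerises C1 or HCl is lost. Fallback (lithiation–borylation with a chiral carbenoid, setting out from 18 and 12 and returning at 21): Grignard 18 is added to formaldehyde (cracked paraformaldehyde, THF) to give 2-[2,4-bis(benzyloxy)-6-(methoxymethoxy)phenyl]ethanol F1. Treatment with N,N-diisopropylcarbamoyl chloride and Et3N in hot toluene gives the N,N-diisopropylcarbamate F2. Deprotonation with s-BuLi/(−)-sparteine in Et2O at −78 °C should give the (S)-α-lithio carbamate F3. F3 is borylated by 12 with retention, and 1,2-migration of the diarylmethyl group (promoted by MgBr2·OEt2/MeOH on warming) with inversion expels the carbamate and should deliver 21. Here only the methine–C2 bond is formed, and C2 is set by the carbenoid instead of the diol.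

2. Step 6. The benzylic chloride 11 is activated by three ortho/para oxygen donors and may ionise under ZnCl2, scrambling the chloride and hence the methine; attack of 9 at the crowded boron may also be sluggish. Fallback (reversed order of aryl introduction with the enantiomeric auxiliary, then auxiliary exchange, setting out from 5, 9 and 4 and returning at 12): 5 and (1R,2R)-1,2-dicyclohexylethane-1,2-diol give (4R,5R)-4,5-dicyclohexyl-2-(dichloromethyl)-1,3,2-dioxaborolane F4. Grignard 9 and ZnCl2 convert F4 into the (R,R)-DICHED ester of (S)-chloro[3,4-bis(benzyloxy)phenyl]methylboronic acid F5, whose chloride is stabilised by only one para oxygen. Aryllithium 10 (from 4 and n-BuLi) displaces the chloride with inversion to give the (R,R)-DICHED ester of the (R)-diarylmethylboronic acid F6. KHF2 in MeOH/H2O cleaves the diol to give potassium (R)-[3,4-bis(benzyloxy)phenyl](penta-O-benzylcatechin-8-yl)methyltrifluoroborate F7. Me3SiCl and diol 6 in MeCN re-esterify F7 to 12.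

3. Step 11. Wurtz-type homocoupling and self-alkylation of the labile chloride 17 during slow magnesium insertion may leave a weak or unusable Grignard solution. Fallback (tin–lithium exchange in place of direct insertion, setting out from 17 and returning at 18): freshly made 17 is added to Bu3SnLi (from Bu3SnH and LiN(iPr)2, THF, −78 °C), which should capture the chloride at once as tributyl{[2,4-bis(benzyloxy)-6-(methoxymethoxy)phenyl]methyl}stannane F8, a storable compound. n-BuLi (THF, −78 °C) converts F8 into [2,4-bis(benzyloxy)-6-(methoxymethoxy)benzyl]lithium F9, and MgCl2 transmetallates F9 to 18.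

Further compounds
F1 | step 12 | 2-[2,4-bis(benzyloxy)-6-(methoxymethoxy)phenyl]ethanol | COCOc1cc(OCc9ccccc9)cc(OCc9ccccc9)c1CCO
F2 | step 12 | 2-[2,4-bis(benzyloxy)-6-(methoxymethoxy)phenyl]ethyl N,N-diisopropylcarbamate | COCOc1cc(OCc9ccccc9)cc(OCc9ccccc9)c1CCOC(=O)N(C(C)C)C(C)C
F3 | step 12 | (S)-1-lithio-2-[2,4-bis(benzyloxy)-6-(methoxymethoxy)phenyl]ethyl N,N-diisopropylcarbamate | COCOc1cc(OCc9ccccc9)cc(OCc9ccccc9)c1C[C@H]([Li])OC(=O)N(C(C)C)C(C)C
F4 | step 6 | (4R,5R)-4,5-dicyclohexyl-2-(dichloromethyl)-1,3,2-dioxaborolane | ClC(Cl)B1O[C@H](C2CCCCC2)[C@@H](C2CCCCC2)O1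
F5 | step 6 | (R,R)-DICHED ester of (S)-chloro[3,4-bis(benzyloxy)phenyl]methylboronic acid | Cl[C@@H](B1O[C@H](C2CCCCC2)[C@@H](C2CCCCC2)O1)c1ccc(OCc9ccccc9)c(OCc9ccccc9)c1
F6 | step 6 | (R,R)-DICHED ester of (R)-[3,4-bis(benzyloxy)phenyl](penta-O-benzylcatechin-8-yl)methylboronic acid | B1(O[C@H](C2CCCCC2)[C@@H](C2CCCCC2)O1)[C@H](c1ccc(OCc9ccccc9)c(OCc9ccccc9)c1)c1c(OCc9ccccc9)cc(OCc9ccccc9)c3c1O[C@H](c1ccc(OCc9ccccc9)c(OCc9ccccc9)c1)[C@@H](OCc9ccccc9)C3
F7 | step 6 | potassium (R)-[3,4-bis(benzyloxy)phenyl](penta-O-benzylcatechin-8-yl)methyltrifluoroborate | [K+].F[B-](F)(F)[C@H](c1ccc(OCc9ccccc9)c(OCc9ccccc9)c1)c1c(OCc9ccccc9)cc(OCc9ccccc9)c3c1O[C@H](c1ccc(OCc9ccccc9)c(OCc9ccccc9)c1)[C@@H](OCc9ccccc9)C3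
F8 | step 11 | tributyl{[2,4-bis(benzyloxy)-6-(methoxymethoxy)phenyl]methyl}stannane | COCOc1cc(OCc9ccccc9)cc(OCc9ccccc9)c1C[Sn](CCCC)(CCCC)CCCC
F9 | step 11 | [2,4-bis(benzyloxy)-6-(methoxymethoxy)benzyl]lithium | COCOc1cc(OCc9ccccc9)cc(OCc9ccccc9)c1C[Li]
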